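The pitfall in a row of flasks like these was to rank them by the catalyst or partner each held, when the percent asked for is counted on the starting material charged. So I counted turnovers instead: how many rounds each catalyst must make to use up the charge, against how many it gets in the time.

| flask | starting material | partner | free catalyst | remark | time |
|---|---|---|---|---|---|
| noon | 0.21 M | 0.21 M | 0.082 mM | run made earlier |  |
| summer | 0.21 M | 0.21 M | 0.41 mM | run made earlier |  |
| midnight | 0.21 M | 0.25 M | 0.42 mM | run made earlier |  |
| alder | 0.40 M | 0.0800 M | 0.10 mM |  | 40 h |
| maple | 0.21 M | 0.400 M | 0.10 mM |  | 40 h |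
| birch | 0.21 M | 0.210 M | 0.42 mM |  | 40 h |
| elm | 0.21 M | 0.210 M | 0.60 mM |  | 40 h |
| ash | 0.050 M | 0.300 M | 0.42 mM |  | 40 h |
| larch | 0.21 M | 0.100 M | 0.20 mM |  | 40 h |

| run | time / h | target / % | starting material / % |
|---|---|---|---|
| noon | 2.50 | 1.1 | 100.2 |
| noon | 5.00 | 1.7 | 98.7 |
| noon | 12.0 | 3.4 | 96.9 |
| noon | 30.0 | 8.8 | 91.6 |
| summer | 8.00 | 11.3 | 87.5 |
| summer | 15.0 | 18.4 | 78.9 |
| summer | 20.0 | 23.5 | 73.4 |
| summer | 30.0 | 28.9 | 62.9 |
| midnight | 4.00 | 6.9 | 93.4 |
| midnight | 10.0 | 15.2 | 82.9 |
| midnight | 20.0 | 26.0 | 70.1 |
| midnight | 30.0 | 32.1 | 58.3 |

(readings scatter by 0.5 percentage points)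

1. the flasks by amount of target, in percent of the starting material charged, highest first, at 40 h (alder / maple / birch / elm / ash / larch)
2. the amount of target, in percent of the starting material charged of the flask you put first, at 40 h
3. the amount of target, in percent of the starting material charged of the flask you put last, at 40 h



From its first reading at 8.00 h, I read that the summer run turned its catalyst over at 8.00 h⁻¹, the turnover rate (turnover frequency). Ash asked for 119 turnovers, fewer than any other flask. Scaling that rate with the product of starting material and partner, I got 0.915 turnovers available per turnover asked for ash, which as a pseudo-first-order decay left 40.1% of its starting material by my reckoning.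

That scaling was my weak link, since each of the earlier runs held 0.21 M of starting material. So I reforged it from the readings of the summer run, whose rate fell from 0.0156 h⁻¹ early to 0.0105 h⁻¹ late, while the starting material fell to 0.727 of its early level. Taking partner to fall together with it, I read an apparent order n of 0.623 in each. Ash's product of the two charges, taken over the summer run's and raised to that power, gave 1.37, the turnover ratio: turnovers available in the time over turnovers asked.

The summer balance had a gap of 8.20% at 30.0 h. Taking that gap as target lost, and target as rising roughly in a line, I read a loss of 0.0189 h⁻¹, at a catalyst charge close to ash's. Two first-order steps then gave 48.1% of target in ash, my top. For alder, with 4000 turnovers asked, the most of any flask, the ratio was 0.0655, so about 6.34%, my low. Between these two I ranked by the same ratio: elm 0.915, birch 0.640, maple 0.228, larch 0.192.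

The forecast, from “a rate first order in catalyst and in both starting material and partner”, gave ash > elm > birch > maple > larch > alder, top 40% and low 5.1%. Its top stood below mine.

The flasks gave ash > elm > birch > maple > larch > alder, with top 49.6% and low 4.77%, so the forecast's order stood and its top fell 9.6 percentage points short.

    partner + catalyst intermediate A → catalyst intermediate B (k = 0.0440 M⁻¹ s⁻¹)
    catalyst intermediate B → free catalyst + target (k = 0.00720 s⁻¹)
    starting material + free catalyst ⇌ catalyst intermediate A (K = 4.10 M⁻¹, k = 0.0610 M⁻¹ s⁻¹)
    target + free catalyst ⇌ isomer of the product + free catalyst, rate k4*[free catalyst]*[target] forward; the back reaction follows from the equilibrium constant (K = 0.960, k = 0.0220 M⁻¹ s⁻¹)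

Ash had not come to rest at 40.0 h: my ratio for it stood near 1.37, and 23.9% of the starting material was still there. At ten times the time my ratio is 13.7 and the starting material in ash stands at 0%. Yet target in ash moves just from 49.6% to 51.0%, while isomer of the product climbs from 26.4% to 49.0%.

On a second flask, the same as ash but with 0.51 M of partner, my ratio is 1.91, which by my reckoning leaves 14.8% of the starting material and gives 53.2% of target. That flask gives 15% of the starting material left and 54.3% of target.

The numbers in the tables are simulated for an exercise.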